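**Retrosynthetic overview**

- Feature: in the flavanone, O1 on C2 lies β to the C4 carbonyl (C4–C3–C2–O1). A carbanion or enolate at C3 would expel the C8a aryloxide from C2, opening ring C to the chalcone and erasing the C2 stereocentre. Ring C is therefore closed with C4 as the nucleophile and C3 as the electrophile.
- Target ⇐ 5-O-methoxymethyl flavanone ⇐ spiro-1,3-dithiane at C4 (carbonyl unmasked only after ring closure).
- Key disconnection C3–C4: a 2-lithio-2-aryl-1,3-dithiane (C4, on C4a of ring A) displaces a primary tosylate (C3). Ring C is the only ring formed; rings A and B are bought.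
- C2–O1 comes from Mitsunobu inversion of methyl (S)-mandelate by the ring A phenol (C8a–OH); the ester is then reduced and tosylated to supply C3.
- Ring A comes from 2,4,6-trihydroxybenzaldehyde by C-prenylation (C8), 4-O-prenylation (O7) and 6-O-methoxymethylation (O5).

Key step: step 8

Assumption: the target is the (2S) enantiomer (priorities at C2: O1 > phenyl > C3 > H, as encoded by the SMILES). Flavanone numbering (O1, C2, C3, C4, C4a, C5–C8, C8a) is used for positions in all intermediates.

**Route**

Step 1
Reactants: 1 2,4,6-trihydroxybenzaldehyde; 2 1-bromo-3-methylbut-2-ene (prenyl bromide)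
Product: 3 2,4,6-trihydroxy-3-(3-methylbut-2-enyl)benzaldehyde
Conditions: 2 (1.0 equiv), 10% aq. KOH, 0 °C → rt
Reagents that add atoms: none
Why: Phenoxide C-alkylation (nuclear prenylation) of a phloroglucinol aldehyde; in water the phenoxide oxygens are hydrogen-bonded, so the ambident anion should attack the allylic bromide through ring carbon, and C3 and C5 are equivalent by symmetry, so only one mono-C-prenyl isomer can form.

Step 2
Reactants: 3 2,4,6-trihydroxy-3-(3-methylbut-2-enyl)benzaldehyde; 2 1-bromo-3-methylbut-2-ene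
Product: 4 2,6-dihydroxy-3-(3-methylbut-2-enyl)-4-(3-methylbut-2-enyloxy)benzaldehyde
Conditions: 2 (1.05 equiv), K2CO3 (1.0 equiv), acetone, rt
Reagents that add atoms: none
Why: Williamson etherification; the 4-OH, para to the formyl group and not engaged in a hydrogen bond to it, is the most acidic and most nucleophilic hydroxyl, so one equivalent of bromide with a weak base in an aprotic solvent should etherify it alone.

Step 3
Reactants: 4 2,6-dihydroxy-3-(3-methylbut-2-enyl)-4-(3-methylbut-2-enyloxy)benzaldehyde
Product: 5 2-hydroxy-6-(methoxymethoxy)-3-(3-methylbut-2-enyl)-4-(3-methylbut-2-enyloxy)benzaldehyde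
Conditions: MOMCl (1.05 equiv), i-Pr2NEt, CH2Cl2, 0 °C
Reagents that add atoms: chloromethyl methyl ether (MOMCl), COCCl
Why: Williamson-type O-alkylation with an α-chloro ether; the 6-OH is flanked only by H-5 whereas the 2-OH is wedged between the formyl group and the prenyl CH2, and once one ortho hydroxyl is capped the other is locked in the hydrogen bond to C=O and should stay free.

Step 4
Reactants: 5 2-hydroxy-6-(methoxymethoxy)-3-(3-methylbut-2-enyl)-4-(3-methylbut-2-enyloxy)benzaldehyde; 6 methyl (S)-mandelate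
Product: 7 methyl (2R)-2-[2-formyl-3-(methoxymethoxy)-6-(3-methylbut-2-enyl)-5-(3-methylbut-2-enyloxy)phenoxy]-2-phenylacetate
Conditions: PPh3, DIAD, toluene, 0 °C → rt
Reagents that add atoms: none
Why: Mitsunobu etherification; the salicylaldehyde-type phenol is acidic enough to protonate the betaine and its phenoxide displaces the oxyphosphonium of the α-hydroxy ester by SN2 with inversion, turning the (S)-carbinol into the (R)-aryl ether that becomes C2 with O1 attached, the ester group disfavouring ionisation at the benzylic carbon.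

Step 5
Reactants: 7 methyl (2R)-2-[2-formyl-3-(methoxymethoxy)-6-(3-methylbut-2-enyl)-5-(3-methylbut-2-enyloxy)phenoxy]-2-phenylacetate; 8 propane-1,3-dithiol
Product: 9 methyl (2R)-2-[2-(1,3-dithian-2-yl)-3-(methoxymethoxy)-6-(3-methylbut-2-enyl)-5-(3-methylbut-2-enyloxy)phenoxy]-2-phenylacetate
Conditions: 8 (1.1 equiv), Hf(OTf)4 (2 mol %), CH2Cl2, 0 °C → rt
Reagents that add atoms: none
Why: Lewis-acid-catalysed dithioacetalisation of an aromatic aldehyde; a low loading of a water-tolerant triflate at low temperature is chosen to spare the methoxymethyl ether, the aryl prenyl ether and the alkenes, and the base-free medium should prevent both epimerisation of the α-aryloxy ester and its aldol addition to the neighbouring formyl group.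

Step 6
Reactants: 9 methyl (2R)-2-[2-(1,3-dithian-2-yl)-3-(methoxymethoxy)-6-(3-methylbut-2-enyl)-5-(3-methylbut-2-enyloxy)phenoxy]-2-phenylacetate
Product: 10 (2R)-2-[2-(1,3-dithian-2-yl)-3-(methoxymethoxy)-6-(3-methylbut-2-enyl)-5-(3-methylbut-2-enyloxy)phenoxy]-2-phenylethan-1-ol
Conditions: LiBH4, THF, 0 °C → rt
Reagents that add atoms: none
Why: Borohydride reduction of an α-aryloxy-activated methyl ester to the primary alcohol; LiBH4 is weakly basic, so the α-stereocentre should not epimerise before the carbonyl is gone, and the dithiane, acetal and alkenes are inert to it.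

Step 7
Reactants: 10 (2R)-2-[2-(1,3-dithian-2-yl)-3-(methoxymethoxy)-6-(3-methylbut-2-enyl)-5-(3-methylbut-2-enyloxy)phenoxy]-2-phenylethan-1-ol
Product: 11 (2R)-2-[2-(1,3-dithian-2-yl)-3-(methoxymethoxy)-5-(3-methylbut-2-enyloxy)-6-(3-methylbut-2-enyl)phenoxy]-2-phenylethyl 4-methylbenzenesulfonate
Conditions: TsCl, Et3N, DMAP (cat.), CH2Cl2, 0 °C → rt
Reagents that add atoms: 4-methylbenzenesulfonyl chloride (TsCl), Cc1ccc(cc1)S(Cl)(=O)=O
Why: Sulfonylation of the only free hydroxyl, a primary alcohol; the stereocentre no longer carries an acidic hydrogen and is not touched.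

Step 8
Reactants: 11 (2R)-2-[2-(1,3-dithian-2-yl)-3-(methoxymethoxy)-5-(3-methylbut-2-enyloxy)-6-(3-methylbut-2-enyl)phenoxy]-2-phenylethyl 4-methylbenzenesulfonate
Product: 13 (2S)-5-(methoxymethoxy)-7-(3-methylbut-2-enyloxy)-8-(3-methylbut-2-enyl)-2-phenylspiro[chromane-4,2'-[1,3]dithiane], via 2-lithio-1,3-dithiane tosylate 12 (not isolated)
Conditions: n-BuLi (1.05 equiv), THF, −78 °C, 30 min; then −78 → 0 °C
Reagents that add atoms: none
Why: n-BuLi, pre-coordinated by the neighbouring OMOM oxygen, removes the dithioacetal hydrogen on the future C4 to give lithiated dithiane 12, whose carbanion displaces the primary tosylate at C3 by intramolecular SN2 and so forms the C3–C4 bond with C4 masked as its dithioketal. The closest known reaction type is the Corey–Seebach alkylation of 2-lithio-1,3-dithianes with primary arenesulfonates, used here in its ring-forming variant. Ring C is closed in the 6-exo-tet mode, the rigid C4a–C8a–O1 segment of ring A holding carbanion and sulfonate close together. No stereocentre is created: the spiro carbon C4 is achiral and C2 is not a reacting centre, so the configuration fixed by the Mitsunobu inversion is carried over, the descriptor changing from R to S only because CH2OTs outranks phenyl while C3H2 in the product does not. The step needs deprotonation at the dithiane C–H and not at the benzylic C2–H (which would lead to β-elimination of the tosylate or to Wittig rearrangement) nor attack of the base on the sulfonate; the far higher acidity of the hydrogen between two sulfur atoms, the low temperature and the single equivalent of base should secure this. Because the carbanion sits on C4 there is never an enolate β to O1, so the aryloxide cannot be expelled from C2.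

Step 9
Reactants: 13 (2S)-5-(methoxymethoxy)-7-(3-methylbut-2-enyloxy)-8-(3-methylbut-2-enyl)-2-phenylspiro[chromane-4,2'-[1,3]dithiane]
Product: 14 (2S)-5-(methoxymethoxy)-7-(3-methylbut-2-enyloxy)-8-(3-methylbut-2-enyl)-2-phenylchroman-4-one
Conditions: MeI (excess), CaCO3, MeCN/H2O 4:1, 40 °C
Reagents that add atoms: water, O
Why: Alkylative dithioketal hydrolysis; S-methylation creates a sulfonium leaving group, the electron-rich aryl ring assists ionisation to the thionium ion and water delivers the C4 carbonyl oxygen, while the CaCO3 buffer keeps the medium near neutral so that the acetal, the prenyl ether and the β-aryloxy ketone at C2 should be undisturbed.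

Step 10
Reactants: 14 (2S)-5-(methoxymethoxy)-7-(3-methylbut-2-enyloxy)-8-(3-methylbut-2-enyl)-2-phenylchroman-4-one
Product: 15 (2S)-5-hydroxy-7-(3-methylbut-2-enyloxy)-8-(3-methylbut-2-enyl)-2-phenylchroman-4-one
Conditions: HCl (0.5 M in MeOH), 0 °C → rt
Reagents that add atoms: none
Why: Acid-catalysed acetal exchange (methoxymethyl ether cleavage); the 5-O-acetal peri to the C4 carbonyl is activated by chelation and should fall off under conditions too mild to ionise the aryl prenyl ether, to add methanol to the trisubstituted alkenes or to open ring C at C2.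

**Compound list**

1 | 2,4,6-trihydroxybenzaldehyde | O=Cc1c(O)cc(O)cc1O | starting material
2 | 1-bromo-3-methylbut-2-ene (prenyl bromide) | CC(C)=CCBr | starting material
3 | 2,4,6-trihydroxy-3-(3-methylbut-2-enyl)benzaldehyde | O=Cc1c(O)cc(O)c(CC=C(C)C)c1O | intermediate
4 | 2,6-dihydroxy-3-(3-methylbut-2-enyl)-4-(3-methylbut-2-enyloxy)benzaldehyde | O=Cc1c(O)cc(OCC=C(C)C)c(CC=C(C)C)c1O | intermediate
5 | 2-hydroxy-6-(methoxymethoxy)-3-(3-methylbut-2-enyl)-4-(3-methylbut-2-enyloxy)benzaldehyde | O=Cc1c(OCOC)cc(OCC=C(C)C)c(CC=C(C)C)c1O | intermediate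
6 | methyl (S)-mandelate | COC(=O)[C@@H](O)c1ccccc1 | starting material
7 | methyl (2R)-2-[2-formyl-3-(methoxymethoxy)-6-(3-methylbut-2-enyl)-5-(3-methylbut-2-enyloxy)phenoxy]-2-phenylacetate | COC(=O)[C@H](Oc1c(C=O)c(OCOC)cc(OCC=C(C)C)c1CC=C(C)C)c1ccccc1 | intermediate
8 | propane-1,3-dithiol | SCCCS | starting material
9 | methyl (2R)-2-[2-(1,3-dithian-2-yl)-3-(methoxymethoxy)-6-(3-methylbut-2-enyl)-5-(3-methylbut-2-enyloxy)phenoxy]-2-phenylacetate | COC(=O)[C@H](Oc1c(C2SCCCS2)c(OCOC)cc(OCC=C(C)C)c1CC=C(C)C)c1ccccc1 | intermediate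
10 | (2R)-2-[2-(1,3-dithian-2-yl)-3-(methoxymethoxy)-6-(3-methylbut-2-enyl)-5-(3-methylbut-2-enyloxy)phenoxy]-2-phenylethan-1-ol | OC[C@H](Oc1c(C2SCCCS2)c(OCOC)cc(OCC=C(C)C)c1CC=C(C)C)c1ccccc1 | intermediate
11 | (2R)-2-[2-(1,3-dithian-2-yl)-3-(methoxymethoxy)-5-(3-methylbut-2-enyloxy)-6-(3-methylbut-2-enyl)phenoxy]-2-phenylethyl 4-methylbenzenesulfonate | Cc1ccc(cc1)S(=O)(=O)OC[C@@H](c1ccccc1)Oc1c(C2SCCCS2)c(OCOC)cc(OCC=C(C)C)c1CC=C(C)C | intermediate
12 | (2R)-2-[2-(2-lithio-1,3-dithian-2-yl)-3-(methoxymethoxy)-5-(3-methylbut-2-enyloxy)-6-(3-methylbut-2-enyl)phenoxy]-2-phenylethyl 4-methylbenzenesulfonate | Cc1ccc(cc1)S(=O)(=O)OC[C@@H](c1ccccc1)Oc1c(C2([Li])SCCCS2)c(OCOC)cc(OCC=C(C)C)c1CC=C(C)C | intermediate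
13 | (2S)-5-(methoxymethoxy)-7-(3-methylbut-2-enyloxy)-8-(3-methylbut-2-enyl)-2-phenylspiro[chromane-4,2'-[1,3]dithiane] | CC(C)=CCOc1cc(OCOC)c2c(c1CC=C(C)C)O[C@H](c1ccccc1)CC21SCCCS1 | intermediate
14 | (2S)-5-(methoxymethoxy)-7-(3-methylbut-2-enyloxy)-8-(3-methylbut-2-enyl)-2-phenylchroman-4-one | CC(C)=CCOc1cc(OCOC)c2c(c1CC=C(C)C)O[C@H](c1ccccc1)CC2=O | intermediate
15 | (2S)-5-hydroxy-7-(3-methylbut-2-enyloxy)-8-(3-methylbut-2-enyl)-2-phenylchroman-4-one | CC(C)=CCOc1cc(O)c2c(c1CC=C(C)C)O[C@H](c1ccccc1)CC2=O | target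

**Step count**

Total step count: 10. Longest linear sequence: 10 steps (1 → 15).

**Steps most likely to fail**

Step 8 (ring closure). Metalation of the hindered, twisted aryl dithiane may be slow, so that n-BuLi attacks the sulfonate, or the base or the carbanion may remove H-2 and the tosylate is then lost by β-elimination instead of substitution. The fallback keeps C4 as the acyl anion but makes the two bonds of ring C in the opposite order and sets out from 5. The aldehyde of 5 is thioacetalised as in step 5 to 2-(1,3-dithian-2-yl)-3-(methoxymethoxy)-6-(3-methylbut-2-enyl)-5-(3-methylbut-2-enyloxy)phenol F1. Its phenoxide/dithiane dianion (n-BuLi, 2.2 equiv, THF, −78 → −20 °C) should open commercial (S)-styrene oxide at the CH2 terminus, an electrophile with no leaving group to eliminate, giving (1R)-2-{2-[2-hydroxy-6-(methoxymethoxy)-3-(3-methylbut-2-enyl)-4-(3-methylbut-2-enyloxy)phenyl]-1,3-dithian-2-yl}-1-phenylethan-1-ol F2. Intramolecular Mitsunobu etherification (PPh3, DIAD, THF) then closes O1–C2 with inversion of the (R)-carbinol and comes back to the route at 13.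

Step 5 (dithioacetalisation). The Lewis acid and dithiol may strip the methoxymethyl ether, which is activated by chelation between the formyl and acetal oxygens, before or while the aldehyde is converted. The fallback sets out from 7 and removes the group on purpose, then puts it back. Treatment of 7 with ZnBr2 and excess propane-1,3-dithiol in CH2Cl2 at 0 °C, a medium that both cleaves such acetals and catalyses thioacetalisation, should give methyl (2R)-2-[2-(1,3-dithian-2-yl)-3-hydroxy-6-(3-methylbut-2-enyl)-5-(3-methylbut-2-enyloxy)phenoxy]-2-phenylacetate F3. The now unchelated phenol is re-protected with MOMCl and i-Pr2NEt in CH2Cl2 at 0 °C, which comes back to the route at 9.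

Step 3 (mono-protection). Site selectivity between the 6-OH and the 2-OH may be poor, giving the regioisomeric ether or the bis-ether. The fallback sets out from 1 and makes the regiochemistry a consequence of symmetry and of a sigmatropic shift. 4-O-Prenylation of 1 (2, K2CO3, acetone) gives symmetric 2,6-dihydroxy-4-(3-methylbut-2-enyloxy)benzaldehyde F4. Capping either of its equivalent hydroxyls (MOMCl, i-Pr2NEt) gives 2-hydroxy-6-(methoxymethoxy)-4-(3-methylbut-2-enyloxy)benzaldehyde F5. The remaining phenol is etherified with 3-chloro-3-methylbut-1-yne (CuCl2 cat., DBU, MeCN, 0 °C) to 2-(methoxymethoxy)-6-(2-methylbut-3-yn-2-yloxy)-4-(3-methylbut-2-enyloxy)benzaldehyde F6. Semi-hydrogenation (H2, Pd/CaCO3 poisoned with Pb(OAc)2, quinoline, EtOAc) gives 2-(methoxymethoxy)-6-(2-methylbut-3-en-2-yloxy)-4-(3-methylbut-2-enyloxy)benzaldehyde F7. Warming F7 in toluene (about 110 °C) should trigger the aromatic Claisen rearrangement of the tertiary allyl ether to the only free ortho carbon, well below the temperature at which the primary prenyl ether rearranges, and comes back to the route at 5.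

**Further compounds**

F1 | step 8 | 2-(1,3-dithian-2-yl)-3-(methoxymethoxy)-6-(3-methylbut-2-enyl)-5-(3-methylbut-2-enyloxy)phenol | Oc1c(C2SCCCS2)c(OCOC)cc(OCC=C(C)C)c1CC=C(C)C
F2 | step 8 | (1R)-2-{2-[2-hydroxy-6-(methoxymethoxy)-3-(3-methylbut-2-enyl)-4-(3-methylbut-2-enyloxy)phenyl]-1,3-dithian-2-yl}-1-phenylethan-1-ol | O[C@H](CC1(SCCCS1)c1c(O)c(CC=C(C)C)c(OCC=C(C)C)cc1OCOC)c1ccccc1
F3 | step 5 | methyl (2R)-2-[2-(1,3-dithian-2-yl)-3-hydroxy-6-(3-methylbut-2-enyl)-5-(3-methylbut-2-enyloxy)phenoxy]-2-phenylacetate | COC(=O)[C@H](Oc1c(C2SCCCS2)c(O)cc(OCC=C(C)C)c1CC=C(C)C)c1ccccc1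
F4 | step 3 | 2,6-dihydroxy-4-(3-methylbut-2-enyloxy)benzaldehyde | O=Cc1c(O)cc(OCC=C(C)C)cc1O
F5 | step 3 | 2-hydroxy-6-(methoxymethoxy)-4-(3-methylbut-2-enyloxy)benzaldehyde | O=Cc1c(OCOC)cc(OCC=C(C)C)cc1O
F6 | step 3 | 2-(methoxymethoxy)-6-(2-methylbut-3-yn-2-yloxy)-4-(3-methylbut-2-enyloxy)benzaldehyde | O=Cc1c(OCOC)cc(OCC=C(C)C)cc1OC(C)(C)C#C
F7 | step 3 | 2-(methoxymethoxy)-6-(2-methylbut-3-en-2-yloxy)-4-(3-methylbut-2-enyloxy)benzaldehyde | O=Cc1c(OCOC)cc(OCC=C(C)C)cc1OC(C)(C)C=C
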